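I was asked whether a suspension of solid G with Q is still changing at 30 h, and how much Z.D and dissolved L it then holds.

G 0.10 M; Q 0.200 M; time 30 h

    L → Z (k1 = 5.7 × 10⁻⁴ min⁻¹)
    Q → D (k2 = 9.8 × 10⁻⁴ min⁻¹)
    Z + D ⇌ Z.D (K3 = 53 L mol⁻¹, k3 = 0.0044 L mol⁻¹ min⁻¹)
    G ⇌ L, rate k4*(cs4 - [L]) while solid is left; crystals form when [L] > cs4 (cs4 = 0.065 M, k4 = 8.6 × 10⁻⁴ min⁻¹)

* why nothing more happens at 30 h, or that something still does (for what has run out or reacted, a solid counts together with what of it has only dissolved) (forward and back rates have come level / all of G has reacted / it is still moving / Q has run out first)
* how much Z.D there is at 30 h, in percent of the G charged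
* how much L there is at 30 h, in percent of the G charged

- G is a solid; its amount is given per volume of the solution
- at the start none of G is in solution
- what has only dissolved of G counts as not reacted
- L means what is dissolved; the solid is not counted in it
- the reaction counts as stopped when no species that holds the G changes by six tenths of a point or more over the second half of the time
- run time (flask): 30 h

I followed one rate, the net rate at which L fills the solution. At the start the solid feeds L at 5.59 × 10⁻⁵ M min⁻¹ and L is not yet drained. Two brakes then grow in proportion to L: dissolution slackens with coefficient 8.6 × 10⁻⁴ min⁻¹, and the first step removes L with constant 5.7 × 10⁻⁴ min⁻¹. While solid is left, the filling rate therefore decays exponentially with their sum, the relaxation rate of L, λ = 0.00143 min⁻¹. Over 30 h this accumulated slowing cuts the rate by the factor 0.0762, to 4.26 × 10⁻⁶ M min⁻¹. Integrating the rate puts L at 36.1% of the G charged.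

The solid has by then given up 0.0618 M, less than the 0.10 M charged, so the decay law holds to the end. In the second half of the time L gains 7.8 percentage points, so by the stopping rule I called the flask still moving. My reckoning gives no figure for Z.D, only a ceiling: what has passed the first step, 25.7% of the G charged.

The forecast said it is still moving, with Z.D at 8.1% and L at 36.1%, reasoning that “Z.D is still rising and L + G is still falling, so the system is still moving.”

At 30 h the simulation gives that it is still moving, with L at 36.1% and Z.D at 8.11%. At 30.0 h L was being made 1.21 times as fast as it was used up, each step taken net. The neighbour flask read at 12 h has the same charge, with G still at 68.8%. For that flask λ gives the accumulated factor 0.357, which puts L at 25.1% of the G charged, and the flask reads 25.1%.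

All constants come from no measurement; the flask was simulated.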